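**Plan**
Oxanorbornane numbering: C1 and C4 are the O-bearing bridgeheads (each with CH3), C2 is the CH with the side chain, C3 is CH(CH3), C5/C6 are the CH2CH2 bridge, and O7 is the oxygen. Enabling feature: in ring O7–C1–C2–C3–C4 both C–O carbons are tertiary, and the endo H on C3 lies anti to the C4–O7 bond. Returning that H to C4 gives a tertiary C3 cation β to the C1 alkoxide.
Cuts: first C4–O7 (with the H shift C3→C4), then C1–C2 (retro-Prins). This leads to an acyclic (Z)-δ,ε-unsaturated methyl ketone. Its vinylic C2–CH2 bond is then cut into a primary boronic ester and an E-alkenyl iodide.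
Forward order: the oxane ring forms first, by bromoetherification of a linalool-derived dienol. The two fragments are then joined. The carbocycle and both oxolane rings of the oxanorbornane close together in the last step.
Stereochemistry: oxane C6 comes from (S)-linalool, and oxane C2/C3 from anti addition to an E-alkene. One CH(CH3) centre is set by an enamine-catalysed Michael addition. The Z-alkene arises from a geometry-inverting Zweifel olefination of an E-alkenyl unit.
That single centre and the alkene geometry are relayed into C1, C2, C3 and C4 of the oxanorbornane in the cascade.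

Key step: step 11

Remark: (S)-(+)-linalool (coriandrol) is assumed to be purchasable in high enantiomeric purity.

**Step 1**
Reactants: 1 (S)-(+)-linalool
Product: 2 (2E,6S)-2,6-dimethylocta-2,7-diene-1,6-diol
Conditions: SeO2 (cat.), t-BuOOH, salicylic acid (cat.), CH2Cl2, 0 °C to rt
Reagents that add atoms: tert-butyl hydroperoxide, CC(C)(C)OO
Why: Riley allylic oxidation (ene reaction, then [2,3]-shift) attacks the electron-rich trisubstituted alkene at its E-methyl group only, which fixes the E geometry needed later and leaves the carbinol centre untouched.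

**Step 2**
Reactants: 2 (2E,6S)-2,6-dimethylocta-2,7-diene-1,6-diol
Product: 3 (3S,6E)-8-bromo-3,7-dimethylocta-1,6-dien-3-ol
Conditions: CBr4, PPh3, CH2Cl2, −30 to 0 °C
Reagents that add atoms: carbon tetrabromide, BrC(Br)(Br)Br
Why: Appel reaction: the oxyphosphonium salt forms only at the unhindered primary allylic hydroxyl and is displaced by bromide in an SN2 manner at low temperature, so the tertiary allylic alcohol, its stereocentre and the E-alkene stay unchanged.

**Step 3**
Reactants: 3 (3S,6E)-8-bromo-3,7-dimethylocta-1,6-dien-3-ol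
Product: 4 (3S,6E)-3,7-dimethyl-9-(4,4,5,5-tetramethyl-1,3,2-dioxaborolan-2-yl)nona-1,6-dien-3-ol
Conditions: CH2(Bpin)2, NaOt-Bu (excess), THF, rt
Reagents that add atoms: bis(pinacolatoboryl)methane, CC1(C)OB(CB2OC(C)(C)C(C)(C)O2)OC1(C)C
Why: Deborylative alkylation of a geminal bis(boronate): tert-butoxide removes one boryl group and the boron-stabilised carbanion displaces the primary allylic bromide by SN2, which adds the CH2–Bpin unit without touching a stereocentre.

**Step 4**
Reactants: 4 (3S,6E)-3,7-dimethyl-9-(4,4,5,5-tetramethyl-1,3,2-dioxaborolan-2-yl)nona-1,6-dien-3-ol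
Product: 5 2-{2-[(2S,3R,6S)-3-bromo-6-ethenyl-2,6-dimethyloxan-2-yl]ethyl}-4,4,5,5-tetramethyl-1,3,2-dioxaborolane
Conditions: 2,4,4,6-tetrabromocyclohexa-2,5-dienone (TBCO), MeNO2, −20 to 0 °C; chromatography
Reagents that add atoms: TBCO, O=C1C(Br)=CC(Br)(Br)C=C1Br
Why: Bromonium-induced 6-endo (Markovnikov) etherification through a chair: anti addition of Br and O across the E-alkene sets oxane C3 (Br equatorial) and C2 (side chain equatorial, CH3 axial) relative to each other, C6 comes from linalool, and because face selection relative to C6 should be weak, the isomer of opposite configuration at C2 and C3 is removed by chromatography.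

**Step 5**
Reactants: 6 propanal; 7 but-3-en-2-one (methyl vinyl ketone)
Product: 8 (2S)-2-methyl-5-oxohexanal
Conditions: (R)-2-[methoxy(diphenyl)methyl]pyrrolidine (5 mol %), ethyl 3,4-dihydroxybenzoate (20 mol %), neat, 4 °C
Reagents that add atoms: none
Why: Enamine-catalysed asymmetric Michael addition: the E-enamine of propanal adds to the enone from the face not covered by the methoxydiphenylmethyl group, which sets the (S) methyl-bearing centre.

**Step 6**
Reactants: 8 (2S)-2-methyl-5-oxohexanal
Product: 9 (5S)-5-methylhept-6-yn-2-one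
Conditions: dimethyl (1-diazo-2-oxopropyl)phosphonate, K2CO3, MeOH, 0 °C to rt
Reagents that add atoms: dimethyl (1-diazo-2-oxopropyl)phosphonate, COP(=O)(OC)C(=[N+]=[N-])C(C)=O
Why: Ohira–Bestmann (Seyferth–Gilbert) homologation converts the aldehyde into the terminal alkyne much faster than it touches the ketone, and the mild carbonate conditions should keep the α-centre intact.

**Step 7**
Reactants: 9 (5S)-5-methylhept-6-yn-2-one
Product: 10 2-methyl-2-[(3S)-3-methylpent-4-yn-1-yl]-1,3-dioxolane
Conditions: HOCH2CH2OH, PPTS (cat.), benzene, reflux, Dean–Stark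
Reagents that add atoms: ethylene glycol, OCCO
Why: Acid-catalysed ketalisation with azeotropic removal of water masks the ketone against the organoaluminium and organolithium reagents of the next two steps, and the propargylic centre is not affected.

**Step 8**
Reactants: 10 2-methyl-2-[(3S)-3-methylpent-4-yn-1-yl]-1,3-dioxolane
Product: 12 2-[(3S,4E)-5-iodo-3,4-dimethylpent-4-en-1-yl]-2-methyl-1,3-dioxolane, via alkenylalane 11 (not isolated)
Conditions: Me3Al, Cp2ZrCl2 (20 mol %), H2O (additive), CH2Cl2, −23 °C; then I2, THF, −23 to 0 °C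
Reagents that add atoms: trimethylaluminium, C[Al](C)C; iodine, II
Why: Negishi zirconium-catalysed carboalumination adds CH3 and Al syn across the terminal alkyne with CH3 at the internal carbon, iodinolysis with retention gives the E-iodide, and the water-accelerated low-temperature variant should spare the ketal.

**Step 9**
Reactants: 12 2-[(3S,4E)-5-iodo-3,4-dimethylpent-4-en-1-yl]-2-methyl-1,3-dioxolane; 5 2-{2-[(2S,3R,6S)-3-bromo-6-ethenyl-2,6-dimethyloxan-2-yl]ethyl}-4,4,5,5-tetramethyl-1,3,2-dioxaborolane
Product: 16 2-{(3S,4Z)-7-[(2S,3R,6S)-3-bromo-6-ethenyl-2,6-dimethyloxan-2-yl]-3,4-dimethylhept-4-en-1-yl}-2-methyl-1,3-dioxolane, via alkenyllithium 13 (not isolated), via boronate complex 14 (not isolated), via iodoboronate 15 (not isolated)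
Conditions: 12, t-BuLi (2 equiv), Et2O, −78 °C; 5, THF, −78 to 0 °C; I2, THF, −78 °C; NaOMe, MeOH, −78 °C to rt
Reagents that add atoms: none
Why: Zweifel olefination: iodine–lithium exchange with retention, boronate formation at the primary boronic ester (faster than any attack on the hindered equatorial bromide), iodonium-triggered 1,2-migration of the alkyl group anti to iodine, and anti elimination of boron and iodine together invert the alkene geometry, so the E-alkenyl unit gives the Z-trisubstituted alkene.

**Step 10**
Reactants: 16 2-{(3S,4Z)-7-[(2S,3R,6S)-3-bromo-6-ethenyl-2,6-dimethyloxan-2-yl]-3,4-dimethylhept-4-en-1-yl}-2-methyl-1,3-dioxolane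
Product: 17 (5S,6Z)-9-[(2S,3R,6S)-3-bromo-6-ethenyl-2,6-dimethyloxan-2-yl]-5,6-dimethylnon-6-en-2-one
Conditions: PPTS (cat.), THF–H2O (4:1), 50 °C
Reagents that add atoms: water, O
Why: Mild acid-catalysed ketal hydrolysis frees the methyl ketone, and the buffered acid is too weak to ionise the tertiary allylic ether or to move the Z-alkene.

**Step 11**
Reactants: 17 (5S,6Z)-9-[(2S,3R,6S)-3-bromo-6-ethenyl-2,6-dimethyloxan-2-yl]-5,6-dimethylnon-6-en-2-one
Product: 18 dactylopyranoid, (2S,3R,6S)-3-bromo-6-ethenyl-2,6-dimethyl-2-{2-[(1R,2R,3R,4S)-1,3,4-trimethyl-7-oxabicyclo[2.2.1]heptan-2-yl]ethyl}oxane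
Conditions: MeAlCl2 (2.0 equiv), CH2Cl2 (0.01 M), −78 to −30 °C; Et3N, then aq. NaHCO3
Reagents that add atoms: none
Why: Proposed new method: MeAlCl2 activates only the methyl ketone (the two di-tert-alkyl ether oxygens are shielded and the reagent scavenges protons, so no alkene is protonated); C2 of the Z-alkene then attacks C1 in the Markovnikov sense, the axial C4–H migrates suprafacially to the tertiary C3 cation, and the aluminium alkoxide on C1 captures the new tertiary C4 cation, which frees the Lewis acid. The closest known reaction types are the alkylaluminium-halide-initiated Prins cyclization of unsaturated ketones, whose zwitterions evolve by 1,2-hydride shifts, and epoxy-olefin cyclizations that end by oxygen capture to 7-oxanorbornanes; ending the ketone sequence by 1,4-ether capture is the unproven part. Ring closures: the carbocycle C1–C6 forms 6-endo-trig at the alkene (exo at C=O) through a chair, and the transannular C4–O7 bond, made once the flattened C4 tips into a boat, closes the oxolane rings O7–C1–C2–C3–C4 and O7–C1–C6–C5–C4 together. Stereocontrol: the Z geometry puts the side chain axial on C2, so only the chair with axial H (not CH3) on the (S)-C4 centre avoids a 1,3-diaxial alkyl clash, and this fixes the attacked alkene face (C2); the small, charge-attracted oxygen sits axial on C1, trans to the side chain; H arrives on C3 anti to the new C1–C2 bond (H endo, CH3 exo); and O7 enters C4 anti to the departing H, the only face it can reach. The selectivity needed is hydride shift from C4 rather than from C2 or proton loss, and it is secured because the equatorial C2–H is orthogonal to the empty orbital and the doubly complexed alkoxide is too weak a base for the ene pathway.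

**Compound list**
1 | (S)-(+)-linalool | C=C[C@](O)(C)CCC=C(C)C | starting material
2 | (2E,6S)-2,6-dimethylocta-2,7-diene-1,6-diol | C=C[C@](O)(C)CC/C=C(\C)CO | intermediate
3 | (3S,6E)-8-bromo-3,7-dimethylocta-1,6-dien-3-ol | C=C[C@](O)(C)CC/C=C(\C)CBr | intermediate
4 | (3S,6E)-3,7-dimethyl-9-(pinacolatoboryl)nona-1,6-dien-3-ol | C=C[C@](O)(C)CC/C=C(\C)CCB1OC(C)(C)C(C)(C)O1 | intermediate
5 | (2S,3R,6S)-bromo-oxane ethylboronic acid pinacol ester | C=C[C@]1(C)CC[C@@H](Br)[C@](C)(CCB2OC(C)(C)C(C)(C)O2)O1 | intermediate
6 | propanal | CCC=O | starting material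
7 | but-3-en-2-one | CC(=O)C=C | starting material
8 | (2S)-2-methyl-5-oxohexanal | O=C[C@@H](C)CCC(C)=O | intermediate
9 | (5S)-5-methylhept-6-yn-2-one | C#C[C@@H](C)CCC(C)=O | intermediate
10 | 2-methyl-2-[(3S)-3-methylpent-4-yn-1-yl]-1,3-dioxolane | C#C[C@@H](C)CCC1(C)OCCO1 | intermediate
11 | (E)-alkenyl(dimethyl)alane (not isolated) | C[Al](C)/C=C(\C)[C@@H](C)CCC1(C)OCCO1 | intermediate
12 | 2-[(3S,4E)-5-iodo-3,4-dimethylpent-4-en-1-yl]-2-methyl-1,3-dioxolane | I/C=C(\C)[C@@H](C)CCC1(C)OCCO1 | intermediate
13 | (E)-alkenyllithium (not isolated) | [Li]/C=C(\C)[C@@H](C)CCC1(C)OCCO1 | intermediate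
14 | lithium alkenyl(alkyl)pinacolboronate (not isolated) | [Li+].C=C[C@]1(C)CC[C@@H](Br)[C@](C)(CC[B-]2(/C=C(\C)[C@@H](C)CCC3(C)OCCO3)OC(C)(C)C(C)(C)O2)O1 | intermediate
15 | β-iodoalkyl boronic ester, both anti adducts, the two transient centres left open (not isolated) | C=C[C@]1(C)CC[C@@H](Br)[C@](C)(CCC(B2OC(C)(C)C(C)(C)O2)C(C)(I)[C@@H](C)CCC2(C)OCCO2)O1 | intermediate
16 | (3S,4Z)-alkenyl dioxolane | C=C[C@]1(C)CC[C@@H](Br)[C@](C)(CC/C=C(/C)[C@@H](C)CCC2(C)OCCO2)O1 | intermediate
17 | (5S,6Z)-9-[(2S,3R,6S)-3-bromo-6-ethenyl-2,6-dimethyloxan-2-yl]-5,6-dimethylnon-6-en-2-one | C=C[C@]1(C)CC[C@@H](Br)[C@](C)(CC/C=C(/C)[C@@H](C)CCC(C)=O)O1 | intermediate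
18 | dactylopyranoid | C=C[C@]1(C)CC[C@@H](Br)[C@](C)(CC[C@@H]2[C@@H](C)[C@]3(C)CC[C@@]2(C)O3)O1 | target

Total step count: 11. Longest linear sequence: 7 steps (steps 1–4 and 9–11, or steps 5–11).

**Steps most likely to fail**

Step 11.
- What may go wrong: the zwitterion may lose a proton (ene pathway) or fragment back to an open unsaturated ketone. The chair may also be poorly preferred over boat closure, or the Lewis acid may ionise the tertiary allylic C–O bond of the oxane.
- Fallback (from 17 back to 18, known chemistry only): 17 is treated with Me2AlCl (1 equiv, CH2Cl2, −78 to 0 °C). This is an intramolecular carbonyl-ene reaction, with hydrogen transfer from the vinylic methyl group, and should give the methylenecyclohexanol F1.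
- Catalytic TsOH in CH2Cl2 then moves the exocyclic alkene into the tetrasubstituted position, giving the cyclohexenol F2.
- The same acid closes the ether by the transannular Markovnikov hydroalkoxylation known from the terpinenol to 1,4-cineole conversion. H and O add anti, which puts the C3 methyl group exo and gives 18.

Step 4.
- What may go wrong: 5-exo closure to the oxolane may compete, and the choice of alkene face relative to the carbinol centre may be poor.
- Fallback (from 4 back to 5): 4 is cyclised with Hg(OCOCF3)2 in MeNO2. This oxymercuration is reversible and settles on the six-membered ether.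
- Anion exchange with aqueous KBr gives the organomercury bromide F3, which is purified.
- Electrophilic bromodemercuration (Br2, pyridine, 0 °C, dark) replaces mercury by bromine with retention and gives 5.

Step 9.
- What may go wrong: boronate formation may be incomplete, iodine may be consumed elsewhere, or partial syn elimination may erode the Z geometry.
- Fallback (from 12 and 5 back to 16): the geometry is inverted before the coupling, and a stereoretentive cross-coupling is used.
- 12 is lithiated and quenched with i-PrOBpin to give the E-alkenyl boronic ester F4. Bromine addition followed by NaOMe (anti addition, anti elimination) gives the Z-alkenyl bromide F5.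
- Separately, 5 is converted with KHF2 into the potassium trifluoroborate F6.
- Suzuki–Miyaura coupling of F6 and F5 (PdCl2(dppf), Cs2CO3, toluene–H2O, 80 °C) proceeds with retention and gives 16.

**Further compounds**
F1 | step 11 | (1R,2R,4S)-2-{2-[(2S,3R,6S)-3-bromo-6-ethenyl-2,6-dimethyloxan-2-yl]ethyl}-1,4-dimethyl-3-methylidenecyclohexan-1-ol | C=C[C@]1(C)CC[C@@H](Br)[C@](C)(CC[C@@H]2C(=C)[C@@H](C)CC[C@@]2(C)O)O1
F2 | step 11 | 2-{2-[(2S,3R,6S)-3-bromo-6-ethenyl-2,6-dimethyloxan-2-yl]ethyl}-1,3,4-trimethylcyclohex-3-en-1-ol (hydroxyl trans to the side chain) | C=C[C@]1(C)CC[C@@H](Br)[C@](C)(CC[C@@H]2C(C)=C(C)CC[C@@]2(C)O)O1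
F3 | step 4 | oxan-3-ylmercury bromide corresponding to 5 | C=C[C@]1(C)CC[C@@H]([Hg]Br)[C@](C)(CCB2OC(C)(C)C(C)(C)O2)O1
F4 | step 9 | (E)-alkenylboronic acid pinacol ester from 12 | CC1(C)OB(OC1(C)C)/C=C(\C)[C@@H](C)CCC1(C)OCCO1
F5 | step 9 | 2-[(3S,4Z)-5-bromo-3,4-dimethylpent-4-en-1-yl]-2-methyl-1,3-dioxolane | Br/C=C(/C)[C@@H](C)CCC1(C)OCCO1
F6 | step 9 | potassium trifluoroborate from 5 | [K+].C=C[C@]1(C)CC[C@@H](Br)[C@](C)(CC[B-](F)(F)F)O1
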